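**Retrosynthetic overview**

1. The target is a 2,2-disubstituted 2H-chromen-6-ol. The last skeletal bond made is C2–C1' (pyran C2 to the first side-chain CH2), which is disconnected to a C16 homoallyl Grignard reagent and a 6-silyloxy-2-methyl-4H-chromen-4-one.
2. Enabling feature: in the pyran ring (ring B: O1, C2, C3, C4, C4a, C8a), C2 lies between O1 and the C3=C4 double bond. With C4 at the ketone level, ring B is a flat 4-pyranone whose C2 carries only CH3 and is the β-carbon. O-Silylation makes it an aromatic 4-silyloxybenzopyrylium cation that should accept the alkyl group at C2 under chiral copper catalysis, creating the (2S) quaternary centre. The C4 oxygen is then removed (C=O to CHOH to C3=C4).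
3. Side chain: the (S) ring stereocentre and the ring double bond come from 2,4,4-trimethylcyclohex-2-enone by CBS reduction and Johnson–Claisen 1,3-chirality transfer. The (E)-trisubstituted alkene comes from alkyne methylalumination and oxirane opening.
4. Ring order: the benzene and cyclohexene rings are bought. Ring B is closed first (step 1) and afterwards only changes oxidation level. The key step closes no ring.

Key step: step 10

Assumption: the sense of induction of the copper/bisphosphine catalyst in the key step cannot be predicted with certainty, so the ligand antipode that gives the (2S)-chromanone would be fixed in a pilot run.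

**Route**

Step 1
Reactants: 1 2',5'-dihydroxyacetophenone
Product: 3 6-hydroxy-2-methyl-4H-chromen-4-one, via 1-(2,5-dihydroxyphenyl)butane-1,3-dione 2 (not isolated)
Conditions: NaH (5 equiv), EtOAc, THF, reflux; then conc. HCl, AcOH, 90 °C
Reagents that add atoms: ethyl acetate, CCOC(C)=O
Why: Crossed Claisen condensation of the ketone enolate (formed beside the two phenoxides) with ethyl acetate should give diketone 2, whose 2-hydroxyl then adds to the enolised diketone under acid and loses water (cyclodehydration) to the 4-pyranone, with no stereocentre formed.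

Step 2
Reactants: 3 6-hydroxy-2-methyl-4H-chromen-4-one
Product: 4 2-methyl-6-[(triisopropylsilyl)oxy]-4H-chromen-4-one
Conditions: iPr3SiCl, imidazole, DMF, rt
Reagents that add atoms: triisopropylsilyl chloride, CC(C)[Si](Cl)(C(C)C)C(C)C
Why: Standard silylation of the only free phenol gives a bulky aryl silyl ether that should survive the Grignard, hydride and mild acid steps and be cleaved by fluoride at the end.

Step 3
Reactants: 5 2,4,4-trimethylcyclohex-2-en-1-one
Product: 6 (1R)-2,4,4-trimethylcyclohex-2-en-1-ol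
Conditions: (S)-2-methyl-CBS-oxazaborolidine (10 mol %), BH3·SMe2 (0.7 equiv), THF, −20 °C
Reagents that add atoms: none
Why: CBS reduction, in which the ketone binds to the oxazaborolidine boron with the methyl-substituted alkenyl arm as the large group, so that the (S)-catalyst should deliver hydride in the 1,2-mode to the face that gives the (R)-allylic alcohol.

Step 4
Reactants: 6 (1R)-2,4,4-trimethylcyclohex-2-en-1-ol
Product: 8 ethyl 2-[(1S)-2,6,6-trimethylcyclohex-2-en-1-yl]acetate, via mixed ketene acetal 7 (not isolated)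
Conditions: MeC(OEt)3 (6 equiv), EtCO2H (5 mol %), 140 °C, EtOH distilled off
Reagents that add atoms: triethyl orthoacetate, CCOC(C)(OCC)OCC
Why: Johnson–Claisen rearrangement, in which the [3,3]-shift of ketene acetal 7 is suprafacial on the cyclohexene ring, so the C–O stereocentre is transferred to the new C–C bond at the carbon next to the gem-dimethyl group, setting the (S) ring stereocentre and moving the double bond into the required trisubstituted position in one operation.

Step 5
Reactants: 8 ethyl 2-[(1S)-2,6,6-trimethylcyclohex-2-en-1-yl]acetate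
Product: 9 2-[(1S)-2,6,6-trimethylcyclohex-2-en-1-yl]ethan-1-ol
Conditions: LiAlH4, Et2O, 0 °C
Reagents that add atoms: none
Why: Hydride reduction of the ester to the primary alcohol, which leaves the isolated trisubstituted alkene and the non-epimerisable stereocentre untouched.

Step 6
Reactants: 9 2-[(1S)-2,6,6-trimethylcyclohex-2-en-1-yl]ethan-1-ol
Product: 10 (6S)-6-(2-iodoethyl)-1,5,5-trimethylcyclohex-1-ene
Conditions: I2, PPh3, imidazole, CH2Cl2, 0 °C to rt
Reagents that add atoms: iodine, II
Why: Appel-type iodination, an SN2 displacement of the oxyphosphonium ion at an unhindered primary carbon remote from the stereocentre.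

Step 7
Reactants: 10 (6S)-6-(2-iodoethyl)-1,5,5-trimethylcyclohex-1-ene
Product: 11 (6S)-6-(but-3-yn-1-yl)-1,5,5-trimethylcyclohex-1-ene
Conditions: LiC≡CH·H2NCH2CH2NH2 (1.5 equiv), DMSO, 15 °C to rt
Reagents that add atoms: lithium acetylide (ethylenediamine complex), [Li]C#C
Why: SN2 alkylation of lithium acetylide in DMSO by a primary iodide whose β-carbon is an unbranched CH2 should give the terminal alkyne with little elimination.

Step 8
Reactants: 11 (6S)-6-(but-3-yn-1-yl)-1,5,5-trimethylcyclohex-1-ene
Product: 14 (3E)-4-methyl-6-[(1S)-2,6,6-trimethylcyclohex-2-en-1-yl]hex-3-en-1-ol, via alkenyl(dimethyl)alane 12 (not isolated), via lithium alkenylaluminate 13 (not isolated)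
Conditions: AlMe3 (2.5 equiv), Cp2ZrCl2 (0.25 equiv), CH2Cl2, 0 °C to rt; volatiles removed; nBuLi (1 equiv), hexane/THF, −30 °C; oxirane, −30 °C to rt
Reagents that add atoms: trimethylaluminium, C[Al](C)C; oxirane, C1CO1
Why: Zirconium-catalysed methylalumination of the terminal alkyne (Negishi carboalumination) adds CH3 and Al syn with Al on the terminal carbon, which fixes the (E) geometry, and the derived aluminate 13 should open oxirane with retention of that geometry to give the homoallylic alcohol.

Step 9
Reactants: 14 (3E)-4-methyl-6-[(1S)-2,6,6-trimethylcyclohex-2-en-1-yl]hex-3-en-1-ol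
Product: 15 (6S)-6-[(3E)-6-bromo-3-methylhex-3-en-1-yl]-1,5,5-trimethylcyclohex-1-ene
Conditions: CBr4, PPh3, CH2Cl2, 0 °C
Reagents that add atoms: tetrabromomethane, BrC(Br)(Br)Br
Why: Appel bromination of the primary alcohol under neutral conditions that should not isomerise either trisubstituted alkene.

Step 10
Reactants: 15 (6S)-6-[(3E)-6-bromo-3-methylhex-3-en-1-yl]-1,5,5-trimethylcyclohex-1-ene; 4 2-methyl-6-[(triisopropylsilyl)oxy]-4H-chromen-4-one
Product: 19 (2S)-2-methyl-2-[(3E)-4-methyl-6-[(1S)-2,6,6-trimethylcyclohex-2-en-1-yl]hex-3-en-1-yl]-6-[(triisopropylsilyl)oxy]-2,3-dihydro-4H-chromen-4-one, via homoallylmagnesium bromide 16 (not isolated), via 4-silyloxybenzopyrylium triflate 17 (not isolated), via trimethylsilyl enol ether 18 (not isolated)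
Conditions: 15 (1.5 equiv), Mg, Et2O, rt; separately 4, Me3SiOTf (1.1 equiv), CH2Cl2, rt; then CuBr·SMe2 (5 mol %), Ph-BPE [1,2-bis(trans-2,5-diphenylphospholan-1-yl)ethane] (6 mol %; whichever antipode gives the (2S)-chromanone), −78 °C, slow addition of the Grignard solution; then 1 M HCl, THF, 0 °C
Reagents that add atoms: none
Why: Proposed new method: Me3SiOTf silylates the C4 carbonyl oxygen of 4 to the aromatic benzopyrylium ion 17, Grignard reagent 16 transmetalates to the bisphosphine-bound monovalent copper centre, and the alkylcopper adds to C2 of 17 (π-complexation at C2=C3, a trivalent copper σ-intermediate at C2, reductive elimination) to give silyl enol ether 18, which mild acid hydrolyses to 19. The closest known reaction types are the copper/diphosphine-catalysed enantioselective conjugate addition of Grignard reagents to C2-unsubstituted chromones, the silyl- or boron-Lewis-acid-promoted copper-catalysed Grignard additions to weak or cationic heteroaromatic acceptors, and the enantioselective additions of copper acetylides or silyl ketene acetals to 2-substituted 4-silyloxybenzopyrylium salts that already create a fully substituted C2; what is untested is the combination of a primary alkyl Grignard reagent with a 2-methyl substrate. No ring is closed. The new stereocentre C2 is set by catalyst control, the ligand antipode deciding which face of the planar cation (differentiated at C2 by the in-plane CH3 against O1 and C3) receives the alkyl group, while the remote (S) centre of the side chain should exert no bias, so an error in facial selectivity would appear as a C2 epimer detectable by NMR or HPLC. The step needs attack at C2 and not C4, which the donor-substituted, silyl-shielded C4 and the soft copper nucleophile should secure; addition and not deprotonation of the acidic 2-CH3 group, which slow addition of 16 at −78 °C (transmetalation faster than proton transfer) should secure; and the catalysed pathway over uncatalysed Grignard addition, which the low stationary concentration of 16 should secure.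

Step 11
Reactants: 19 (2S)-2-methyl-2-[(3E)-4-methyl-6-[(1S)-2,6,6-trimethylcyclohex-2-en-1-yl]hex-3-en-1-yl]-6-[(triisopropylsilyl)oxy]-2,3-dihydro-4H-chromen-4-one
Product: 20 (2S,4RS)-2-methyl-2-[(3E)-4-methyl-6-[(1S)-2,6,6-trimethylcyclohex-2-en-1-yl]hex-3-en-1-yl]-6-[(triisopropylsilyl)oxy]-3,4-dihydro-2H-chromen-4-ol
Conditions: NaBH4, MeOH/THF, 0 °C
Reagents that add atoms: none
Why: Borohydride 1,2-reduction of the aryl ketone gives the C4 carbinol as a mixture of epimers, which does not matter because C4 becomes sp2 in step 12, and the cold, weakly basic conditions should leave the C2 aryl ether centre intact.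

Step 12
Reactants: 20 (2S,4RS)-2-methyl-2-[(3E)-4-methyl-6-[(1S)-2,6,6-trimethylcyclohex-2-en-1-yl]hex-3-en-1-yl]-6-[(triisopropylsilyl)oxy]-3,4-dihydro-2H-chromen-4-ol
Product: 21 triisopropyl{[(2S)-2-methyl-2-[(3E)-4-methyl-6-[(1S)-2,6,6-trimethylcyclohex-2-en-1-yl]hex-3-en-1-yl]-2H-chromen-6-yl]oxy}silane
Conditions: TsOH·H2O (5 mol %), toluene, 50 °C
Reagents that add atoms: none
Why: Acid-catalysed E1 dehydration of the benzylic alcohol, in which the C4 cation is stabilised by the ortho ring oxygen O1 and can lose a proton only from C3 because C2 is fully substituted, so the C3=C4 double bond of the 2H-chromene should form without touching C2.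

Step 13
Reactants: 21 triisopropyl{[(2S)-2-methyl-2-[(3E)-4-methyl-6-[(1S)-2,6,6-trimethylcyclohex-2-en-1-yl]hex-3-en-1-yl]-2H-chromen-6-yl]oxy}silane
Product: 22 (2S)-2-methyl-2-[(3E)-4-methyl-6-[(1S)-2,6,6-trimethylcyclohex-2-en-1-yl]hex-3-en-1-yl]-2H-chromen-6-ol
Conditions: Bu4NF, THF, 0 °C
Reagents that add atoms: none
Why: Fluoride cleavage of the aryl silyl ether (driven by Si–F bond formation) should free the phenol under conditions that spare the chromene and both alkenes.

**Compound list**

1 | 2',5'-dihydroxyacetophenone | CC(=O)c1cc(O)ccc1O | starting material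
2 | 1-(2,5-dihydroxyphenyl)butane-1,3-dione | CC(=O)CC(=O)c1cc(O)ccc1O | intermediate
3 | 6-hydroxy-2-methyl-4H-chromen-4-one | CC1=CC(=O)c2cc(O)ccc2O1 | intermediate
4 | 2-methyl-6-[(triisopropylsilyl)oxy]-4H-chromen-4-one | CC1=CC(=O)c2cc(O[Si](C(C)C)(C(C)C)C(C)C)ccc2O1 | intermediate
5 | 2,4,4-trimethylcyclohex-2-en-1-one | CC1=CC(C)(C)CCC1=O | starting material
6 | (1R)-2,4,4-trimethylcyclohex-2-en-1-ol | O[C@@H]1CCC(C)(C)C=C1C | intermediate
7 | 1-ethoxy-1-{[(1R)-2,4,4-trimethylcyclohex-2-en-1-yl]oxy}ethene | C=C(OCC)O[C@@H]1CCC(C)(C)C=C1C | intermediate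
8 | ethyl 2-[(1S)-2,6,6-trimethylcyclohex-2-en-1-yl]acetate | CC1=CCCC(C)(C)[C@@H]1CC(=O)OCC | intermediate
9 | 2-[(1S)-2,6,6-trimethylcyclohex-2-en-1-yl]ethan-1-ol | CC1=CCCC(C)(C)[C@@H]1CCO | intermediate
10 | (6S)-6-(2-iodoethyl)-1,5,5-trimethylcyclohex-1-ene | CC1=CCCC(C)(C)[C@@H]1CCI | intermediate
11 | (6S)-6-(but-3-yn-1-yl)-1,5,5-trimethylcyclohex-1-ene | CC1=CCCC(C)(C)[C@@H]1CCC#C | intermediate
12 | dimethyl[(1E)-2-methyl-4-[(1S)-2,6,6-trimethylcyclohex-2-en-1-yl]but-1-en-1-yl]alumane | CC1=CCCC(C)(C)[C@@H]1CC/C(C)=C/[Al](C)C | intermediate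
13 | lithium butyl(dimethyl)[(1E)-2-methyl-4-[(1S)-2,6,6-trimethylcyclohex-2-en-1-yl]but-1-en-1-yl]aluminate | CC1=CCCC(C)(C)[C@@H]1CC/C(C)=C/[Al-](C)(C)CCCC.[Li+] | intermediate
14 | (3E)-4-methyl-6-[(1S)-2,6,6-trimethylcyclohex-2-en-1-yl]hex-3-en-1-ol | CC1=CCCC(C)(C)[C@@H]1CC/C(C)=C/CCO | intermediate
15 | (6S)-6-[(3E)-6-bromo-3-methylhex-3-en-1-yl]-1,5,5-trimethylcyclohex-1-ene | CC1=CCCC(C)(C)[C@@H]1CC/C(C)=C/CCBr | intermediate
16 | [(3E)-4-methyl-6-[(1S)-2,6,6-trimethylcyclohex-2-en-1-yl]hex-3-en-1-yl]magnesium bromide | CC1=CCCC(C)(C)[C@@H]1CC/C(C)=C/CC[Mg]Br | intermediate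
17 | 2-methyl-6-[(triisopropylsilyl)oxy]-4-[(trimethylsilyl)oxy]chromenylium trifluoromethanesulfonate | Cc1cc(O[Si](C)(C)C)c2cc(O[Si](C(C)C)(C(C)C)C(C)C)ccc2[o+]1.[O-]S(=O)(=O)C(F)(F)F | intermediate
18 | (2S)-2-methyl-2-[(3E)-4-methyl-6-[(1S)-2,6,6-trimethylcyclohex-2-en-1-yl]hex-3-en-1-yl]-6-[(triisopropylsilyl)oxy]-4-[(trimethylsilyl)oxy]-2H-chromene | CC1=CCCC(C)(C)[C@@H]1CC/C(C)=C/CC[C@@]1(C)C=C(O[Si](C)(C)C)c2cc(O[Si](C(C)C)(C(C)C)C(C)C)ccc2O1 | intermediate
19 | (2S)-2-methyl-2-[(3E)-4-methyl-6-[(1S)-2,6,6-trimethylcyclohex-2-en-1-yl]hex-3-en-1-yl]-6-[(triisopropylsilyl)oxy]-2,3-dihydro-4H-chromen-4-one | CC1=CCCC(C)(C)[C@@H]1CC/C(C)=C/CC[C@@]1(C)CC(=O)c2cc(O[Si](C(C)C)(C(C)C)C(C)C)ccc2O1 | intermediate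
20 | (2S,4RS)-2-methyl-2-[(3E)-4-methyl-6-[(1S)-2,6,6-trimethylcyclohex-2-en-1-yl]hex-3-en-1-yl]-6-[(triisopropylsilyl)oxy]-3,4-dihydro-2H-chromen-4-ol | CC1=CCCC(C)(C)[C@@H]1CC/C(C)=C/CC[C@@]1(C)CC(O)c2cc(O[Si](C(C)C)(C(C)C)C(C)C)ccc2O1 | intermediate
21 | triisopropyl{[(2S)-2-methyl-2-[(3E)-4-methyl-6-[(1S)-2,6,6-trimethylcyclohex-2-en-1-yl]hex-3-en-1-yl]-2H-chromen-6-yl]oxy}silane | CC1=CCCC(C)(C)[C@@H]1CC/C(C)=C/CC[C@@]1(C)C=Cc2cc(O[Si](C(C)C)(C(C)C)C(C)C)ccc2O1 | intermediate
22 | (2S)-2-methyl-2-[(3E)-4-methyl-6-[(1S)-2,6,6-trimethylcyclohex-2-en-1-yl]hex-3-en-1-yl]-2H-chromen-6-ol | CC1=CCCC(C)(C)[C@@H]1CC/C(C)=C/CC[C@@]1(C)C=Cc2cc(O)ccc2O1 | target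

**Step count**

Total step count: 13 (steps 1–2 chromone branch, steps 3–9 side-chain branch, steps 10–13 union and end game).
Longest linear sequence: 11 steps (steps 3 to 13, from 5).

**Steps most likely to fail, with fallbacks**

Step 10. The process at risk is the copper-catalysed addition itself: proton transfer from the 2-methyl group of the pyrylium ion to the Grignard reagent may outrun C–C bond formation, and the catalyst may discriminate the two faces of the cation poorly. The fallback sets out from 15 and rejoins the route at 21. It forms the same C2–C1' bond by a stereospecific 1,2-metallate rearrangement of known type. The Grignard reagent 16 made from 15 would be trapped with 2-isopropoxy-4,4,5,5-tetramethyl-1,3,2-dioxaborolane to give the pinacol boronate F1. Commercial (R)-4-(trimethylsilyl)but-3-yn-2-ol would be carbamoylated (iPr2NCOCl, Et3N, toluene, reflux) to the propargylic carbamate F2. Lithiation of F2 (sBuLi, TMEDA, Et2O, −78 °C) and addition of F1 would give a boronate complex. On warming, the side-chain CH2 should migrate from boron to carbon with loss of the carbamate, giving the tertiary boronic ester F3. Oxidation (NaOH, H2O2) should then give the tertiary propargylic alcohol F4. Its configuration follows from that of F2: borylation with retention, migration with inversion, oxidation with retention. Should the borylation prove invertive for this substrate, the (S)-alcohol would be used instead. K2CO3 in MeOH would remove the alkynyl silyl group and give the terminal alkyne F5. Sonogashira coupling (PdCl2(PPh3)2, CuI, Et3N, rt) with (4-bromo-3-iodophenoxy)triisopropylsilane F6, made from commercial 4-bromo-3-iodophenol (iPr3SiCl, imidazole), should take place at the C–I bond and give the aryl alkyne F7. Semihydrogenation (H2, Pd/CaCO3 poisoned with Pb(OAc)2, quinoline, EtOAc) would give the (Z)-allylic alcohol F8. Intramolecular etherification of the tertiary alcohol with the ortho C–Br bond under zerovalent palladium catalysis (Pd(OAc)2, 2-(di-tert-butylphosphino)-1,1'-binaphthyl, Cs2CO3, toluene, 80 °C) would then close ring B and give 21.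

Step 3. The process at risk is facial selection in the hydride transfer to an α-alkyl cyclic enone. Insufficient selectivity would lower the enantiomeric purity of 6 and, after step 10, the diastereomeric purity of every later compound. The fallback sets out from 5 and rejoins at 6. It replaces asymmetric reduction by enzymatic kinetic resolution. Ketone 5 would be reduced without stereocontrol (NaBH4, CeCl3·7H2O, MeOH, 0 °C, Luche reduction) to the racemic allylic alcohol F9. Lipase-catalysed transesterification (lipase from Burkholderia cepacia or Candida antarctica lipase B, vinyl acetate, hexane, rt) should, by the usual empirical rule for secondary alcohols, acylate the (R)-enantiomer to the (R)-acetate F10 and leave the (S)-alcohol F11. After chromatographic separation, methanolysis of F10 (K2CO3, MeOH) would give 6. F11 could be oxidised back to 5 (MnO2, CH2Cl2) and recycled.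

Step 12. The process at risk is the fate of the C4 benzylic cation under acid. Cation–olefin cyclisation onto the side-chain double bond, acid-induced migration of the trisubstituted double bonds, or heterolysis of the C2–O1 bond (which would erode the C2 configuration) may compete with proton loss from C3. The fallback sets out from 19 and rejoins at 21, bypassing 20 and avoiding any carbocation. Ketone 19 would be converted at −78 °C (KN(SiMe3)2, PhNTf2, THF) into the enol triflate F12, which already carries the C3=C4 double bond. The C–O bond would then be reduced with formate under zerovalent palladium catalysis (Pd(OAc)2, PPh3, HCO2H, Bu3N, DMF, 60 °C) to give 21 directly.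

**Further compounds**

F1 | step 10 | 4,4,5,5-tetramethyl-2-[(3E)-4-methyl-6-[(1S)-2,6,6-trimethylcyclohex-2-en-1-yl]hex-3-en-1-yl]-1,3,2-dioxaborolane | CC1=CCCC(C)(C)[C@@H]1CC/C(C)=C/CCB1OC(C)(C)C(C)(C)O1
F2 | step 10 | (2R)-4-(trimethylsilyl)but-3-yn-2-yl N,N-diisopropylcarbamate | C[C@@H](OC(=O)N(C(C)C)C(C)C)C#C[Si](C)(C)C
F3 | step 10 | 2-[(3R,6E)-3,7-dimethyl-9-[(1S)-2,6,6-trimethylcyclohex-2-en-1-yl]-1-(trimethylsilyl)non-6-en-1-yn-3-yl]-4,4,5,5-tetramethyl-1,3,2-dioxaborolane | CC1=CCCC(C)(C)[C@@H]1CC/C(C)=C/CC[C@@](B1OC(C)(C)C(C)(C)O1)(C)C#C[Si](C)(C)C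
F4 | step 10 | (3S,6E)-3,7-dimethyl-9-[(1S)-2,6,6-trimethylcyclohex-2-en-1-yl]-1-(trimethylsilyl)non-6-en-1-yn-3-ol | CC1=CCCC(C)(C)[C@@H]1CC/C(C)=C/CC[C@@](O)(C)C#C[Si](C)(C)C
F5 | step 10 | (3S,6E)-3,7-dimethyl-9-[(1S)-2,6,6-trimethylcyclohex-2-en-1-yl]non-6-en-1-yn-3-ol | CC1=CCCC(C)(C)[C@@H]1CC/C(C)=C/CC[C@@](O)(C)C#C
F6 | step 10 | (4-bromo-3-iodophenoxy)triisopropylsilane | CC(C)[Si](Oc1ccc(Br)c(I)c1)(C(C)C)C(C)C
F7 | step 10 | (3S,6E)-1-{2-bromo-5-[(triisopropylsilyl)oxy]phenyl}-3,7-dimethyl-9-[(1S)-2,6,6-trimethylcyclohex-2-en-1-yl]non-6-en-1-yn-3-ol | CC1=CCCC(C)(C)[C@@H]1CC/C(C)=C/CC[C@@](O)(C)C#Cc1cc(O[Si](C(C)C)(C(C)C)C(C)C)ccc1Br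
F8 | step 10 | (1Z,3S,6E)-1-{2-bromo-5-[(triisopropylsilyl)oxy]phenyl}-3,7-dimethyl-9-[(1S)-2,6,6-trimethylcyclohex-2-en-1-yl]nona-1,6-dien-3-ol | CC1=CCCC(C)(C)[C@@H]1CC/C(C)=C/CC[C@@](O)(C)/C=C\c1cc(O[Si](C(C)C)(C(C)C)C(C)C)ccc1Br
F9 | step 3 | rac-2,4,4-trimethylcyclohex-2-en-1-ol | OC1CCC(C)(C)C=C1C
F10 | step 3 | (1R)-2,4,4-trimethylcyclohex-2-en-1-yl acetate | CC(=O)O[C@@H]1CCC(C)(C)C=C1C
F11 | step 3 | (1S)-2,4,4-trimethylcyclohex-2-en-1-ol | O[C@H]1CCC(C)(C)C=C1C
F12 | step 12 | (2S)-2-methyl-2-[(3E)-4-methyl-6-[(1S)-2,6,6-trimethylcyclohex-2-en-1-yl]hex-3-en-1-yl]-6-[(triisopropylsilyl)oxy]-2H-chromen-4-yl trifluoromethanesulfonate | CC1=CCCC(C)(C)[C@@H]1CC/C(C)=C/CC[C@@]1(C)C=C(OS(=O)(=O)C(F)(F)F)c2cc(O[Si](C(C)C)(C(C)C)C(C)C)ccc2O1
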